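The data come from a simulation with made-up constants, and the scatter is random.

Each Xp made takes one Xa and one Xb, so at every reading c(Xb) is its charge minus c(Xp), while Xc, as a catalyst, appears in no such balance and ought to keep working.

| setting | east | north-west | north | south-east | west |
|---|---|---|---|---|---|
| Xa | 0.600 M | 0.240 M | 0.600 M | 0.600 M | 0.200 M |
| Xb | 0.720 M | 0.360 M | 1.10 M | 0.720 M | 0.240 M |
| Xc | 0.0480 M | 0.0480 M | 0.0480 M | 0.140 M | 0.0480 M |
| time |  |  |  |  | 44 min |

| run | time / min | [Xp] / M |
|---|---|---|
| east run | 7.3 | 0.122 |
| east run | 15 | 0.188 |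
| east run | 22 | 0.225 |
| east run | 29 | 0.250 |
| east run | 37 | 0.267 |
| east run | 44 | 0.276 |
| north-west run | 7.3 | 0.046 |
| north-west run | 15 | 0.080 |
| north-west run | 22 | 0.093 |
| north-west run | 29 | 0.108 |
| north-west run | 37 | 0.112 |
| north-west run | 44 | 0.122 |
| north run | 7.3 | 0.191 |
| north run | 15 | 0.286 |
| north run | 22 | 0.342 |
| north run | 29 | 0.372 |
| north run | 37 | 0.395 |
| north run | 44 | 0.412 |
| south-east run | 7.3 | 0.279 |
| south-east run | 15 | 0.396 |
| south-east run | 22 | 0.444 |
| south-east run | 29 | 0.472 |
| south-east run | 37 | 0.495 |
| south-east run | 44 | 0.507 |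

(readings scatter by 0.003 M)

- Overall: Xa + Xb -> Xp, with Xc as catalyst.
- Constant volume, constant temperature.
- The analysis sees a species whether free or bound.
- "The second partner" is Xb.
- An order is taken over about fifteen percent of the charge, up and down.

1. the power of [Xb] that the first rate follows, about the charge of the east run; measure it at two percent of Xa made into Xp
2. the power of [Xa] that the first rate follows, about the charge of the east run; measure it at two percent of Xa made into Xp (one fixed amount of Xp, the same in the runs compared)
3. Xp in the west run at 44 min, as a share of the Xa charged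
4. which of these the readings show (the catalyst dies in pairs / nothing beyond the main steps / the loaded catalyst dies / the catalyst rests as a dimer / two substrates go astray together)

The east run seems to contradict this. It makes Xp at 0.0167 M min⁻¹ over the first 7.3 min and at 0.00129 M min⁻¹ over the last 7.00 min, yet at 44 min it still holds 0.444 M of Xb and 0.324 M of Xa.

Dividing Xb out clears this up. At 44 min the east run has a dose of 10.1 M⁻¹, the dose being minus the logarithm of the share of Xb left, divided by the c(Xc) charged. The north run, with 1.10 M of Xb, reaches 9.78 M⁻¹ at that time, so the dose hardly follows the Xb charge. In the east run it grows by 3.87 M⁻¹ in the first interval and by 0.418 M⁻¹ in the last, far less. With Xb divided out, that flattening is what to watch: working Xc is fading, which is catalyst deactivation. The north-west run, with less Xa and less Xb, has a dose of 8.62 M⁻¹, lower than the east run. From 22 min to 44 min the dose grows by a fraction 0.385 of its value at 22 min in the north-west run and by 0.290 in the east run, so the north-west run, with less Xa, reads as fading less, and that points to death of the loaded catalyst.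

The west run has the same c(Xc) charged as the east and north-west runs. Stepping along Xa from the north-west run gives, by this reckoning, a dose of 8.46 M⁻¹, hence 0.0801 M of Xp, or 40.1 % of the Xa charged.

The forecast gave 0.97 and 0.27 for the orders and 39.5 %, a little lower than this reckoning, with the verdict the loaded catalyst dies, “suggesting that the Xa-loaded catalyst dies”.

The flask gives 1.0, 0.32, 39.9 % and the loaded catalyst dies.

    Xc + Xa ⇌ Xc.Xa, settled at all times (4.120 M⁻¹)
    Xc.Xa + Xb → Xp + Xc (1.002 M⁻¹ min⁻¹)
    Xc.Xa → G + Xa (0.09060 min⁻¹)

The west result corresponds to a dose of 8.43 M⁻¹ at 44 min, beside 8.46 M⁻¹ reckoned. The north-west run, when its Xp comes to half of its Xa at 42.2 min, stands at a dose of 8.45 M⁻¹. The west run stands lower at 44 min because of the step from Xc.Xa to G + Xa: without that step it reaches 58.4 % instead of 39.9 %, a dose of 13.9 M⁻¹.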